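## Structural features

The target is a 5,6-dihydro-2H-pyran-2-one (ring atoms O1, C2(=O), C3=C4, C5, C6) with one substituent at C6: a ten-carbon chain C1'–C10' that ends in a phenyl ring on C10'. The chain starts with a cis C1'=C2' double bond attached directly to C6, continues through the C3' methylene to three secondary carbinols at C4', C6' and C8' (separated by the C5' and C7' methylenes), and ends in the C9'–C10' link to the arene. The four stereocentres are C6 (S), C4' (R), C6' (S) and C8' (R). No two are adjacent: C4'/C6' are 1,3-syn, C6'/C8' are 1,3-anti, and C6 is 1,5-related to C4' across the alkene, so each centre has to come from a reagent or a catalyst. The fragile elements are the unsaturated lactone (a Michael acceptor that opens with base or nucleophiles), the allylic acyloxy C6–O bond, the Z-alkene (which isomerises once conjugated to a carbonyl group) and the free 1,3,5-triol. The real difficulty is the cis-disubstituted alkene held between two oxygenated stereocentres, C6 and C4', of defined absolute configuration. The key step uses the fact that O(C4')–C4'–C3'–C2'=C1'–C6 is the opened form of a 6-substituted 5,6-dihydro-2H-pyran with C6 as the anomeric carbon. Building that ring by cycloaddition onto a C4' aldehyde fixes C1'=C2' as cis, sets C4', and delivers C6 as a masked aldehyde.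

## Logic of the disconnections

**23 ⇒ 22.** The three O–Si bonds at C4', C6' and C8' are cut. The triol has to stay masked through all basic, oxidising and organometallic steps, and one type of silyl ether on all three oxygens allows a single final operation. The demand on the forward step is a fluoride source that is acidic and not basic, so that the lactone and the Z-alkene survive.

**22 ⇒ 21 ⇒ 20.** The C3=C4 ring alkene is cut (ring-closing metathesis) and then the O1–C2 acyl bond (acylation). The ring alkene is cis by necessity, so it can be made from two terminal alkenes without a geometry problem. This closure was preferred to an aldol/olefination sequence because it avoids a β-hydroxy aldehyde next to the Z-alkene, which would be prone to elimination. The gain is that the whole lactone reduces to the secondary alcohol 20. The demand is that the metathesis catalyst leaves the internal C1'=C2' alkene alone.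

**20 ⇒ 18.** The C5–C6 bond is cut. C6 is an allylic carbinol with no nearby stereocentre, so it is best made by reagent-controlled allyl transfer to the C6 aldehyde. This removes three carbons and the last stereocentre. The forward step must be a clean 1,2-addition at low temperature so that the Z-enal does not isomerise.

**18 ⇒ 17 ⇒ 16 ⇒ 15.** These are changes of functional group, followed by reconnection of the acyl C6–O(C4') bond. The aldehyde carbon of 18 is taken back to the amide carbon of 17, the silyl group on O4' is removed (16), and C6 is rejoined to O4' to give the ring of 15. In the ring, the cis geometry of C1'=C2' is automatic and O4' is tied up. The forward steps need attack of an aluminium amide at the carbonyl carbon and not at C2', silylation before re-closure, and a reduction that stops at the aldehyde.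

**15 ⇒ 13.** The oxidation level at C6 is lowered from lactone to cyclic methyl acetal. This erases the acetal centre as a stereochemical concern and exposes the cycloadduct. The forward step needs hydrolysis and oxidation mild enough for the silyl ethers.

**13 ⇒ 11 + 12.** The C3'–C4' bond and the ring O–C6 bond are cut in a retro-[4+2] sense. One step then builds the ring, two skeletal bonds and C4', from an acyclic aldehyde with two stereocentres and a commercial diene. The demand is catalyst control of the aldehyde face over the resident C6' centre.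

**11 ⇒ 9 ⇒ 8 ⇒ 6.** The aldehyde carbon C4' is read as the cleaved end of a terminal alkene, and the C5'–C6' bond is cut (allyl transfer to the aldehyde carbon of 6). This removes C6'. The forward allylation must be reagent-controlled to give the 1,3-anti relationship to C8'.

**6 ⇒ 4 ⇒ 3 ⇒ 1.** The same two operations are repeated: the aldehyde is taken back to an alkene and the C7'–C8' bond is cut. This ends at the achiral aldehyde 1. The demand is high enantioselectivity in the first allyl transfer, since every later centre is built relative to C8'.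

## Other disconnections considered

**Alternative 1:** The C2'–C7' stretch is folded back into a six-membered carbocycle, the meso ketone A1 (cis-3,5-bis(tert-butyldimethylsilyloxy)cyclohexanone). The forward key step is an enantioselective Baeyer–Villiger oxidation by a cyclohexanone monooxygenase (O2, NADPH recycling). The enzyme-bound flavin hydroperoxide adds to the carbonyl and one of the two enantiotopic α-methylenes migrates to oxygen, giving the seven-membered lactone A2 with C4' and C6' set.

- In its favour: both centres of the syn C4'/C6' pair arise in one catalytic step from an achiral substrate, with air as the oxidant. On stereocentres created per chiral reagent it is better than the chosen plan, whose key step sets only C4' and which uses three stoichiometric boranes elsewhere.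
- Against it here: A2 covers only C2'–C7'. The new oxygen sits on C7', which is a plain methylene in the target, so it must be made a leaving group and displaced by a C8'–C10' unit. C8' then has to be set 1,3-anti in a further operation. C2' arrives as a carboxyl carbon and needs reduction and a Z-selective olefination, so the alkene geometry is not secured by structure. Acceptance of a substrate with two bulky silyloxy groups by the enzyme is uncertain.
- Comparison: structurally it addresses the polyol core and nothing of the alkene or the lactone, whereas the chosen cycloaddition makes the C3'–C4' bond, C4' and the cis alkene together. Mechanistically both are catalytic and equal on that point (enzyme pocket against a chiral Lewis acid). In step count the chosen plan should be shorter, because much more remains to be done after A2.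

**Alternative 2:** The cut is the C1'=C2' double bond. The forward key step is ring-closing metathesis of the acyclic diene A3, the diisopropylsilylene bis-ether joining the C6 allylic oxygen and the C4' homoallylic oxygen. With RuCl2(H2IMes)(PCy3)(=CHPh) (second-generation Grubbs catalyst) it would give the eight-membered 1,3-dioxa-2-silacyclooctene A4 with loss of ethylene.

- In its favour: the ring enforces the cis geometry. On this point it is the equal of the chosen plan, which uses the same idea with a six-membered ring. It is convergent, and no Z-enal is ever handled; both are points on which it is better.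
- Against it here: the step forms no backbone single bond and no stereocentre. The C6-bearing half needs its own asymmetric synthesis and the C4'-bearing half still needs a third allylation of 11. Building an unsymmetrical silylene is a sequential, moisture-sensitive operation that competes with symmetrical coupling. Closure of a medium ring needs high dilution and is slowed by branching at both allylic positions. After A4 the lactone still has to be built from the protected C4 terminus (deprotection, oxidation, Z-olefination, lactonisation).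
- Comparison: the metathesis mechanism is reliable for the geometry but contributes only geometry, whereas the cycloaddition contributes geometry, two bonds and a stereocentre. In step count the alternative is expected to be longer.

**Alternative 3:** Both cis alkenes are traced back to alkynes and the O1–C2 bond is opened, giving the C6-hydroxy diynoate A5. The forward key step is a double semi-hydrogenation over Pd/CaCO3 poisoned with Pb(OAc)2 and quinoline (two equivalents of H2, syn delivery at each triple bond), after which the C6 hydroxyl closes onto the now cis-configured ester in the same flask to give A6, which is the same compound as 22.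

- In its favour: one operation sets both cis geometries and closes the ring. Acetylide and propargyl couplings allow a convergent assembly. The count from 11 to A6 would probably be lower than from 11 to 22 (about six operations against eight), so on step economy it is better. It also avoids a Z-enal.
- Against it here: two triple bonds of different electronic character must both stop at the alkene stage, and the conjugated lactone product is itself reducible. A5 has a C5 methylene between an ynoate and a propargylic carbinol, which invites base-induced isomerisation to allenes. C6 and C4' would rest on asymmetric propargylation or alkynylation (one of them on an ynal), where reagent control is less secure than in allylboration. The key step creates no stereocentre.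
- Comparison: the hydrogenation is a heterogeneous, kinetically controlled reduction whose selectivity is hard to enforce by design. The chosen plan accepts about two more steps in exchange for a key step with catalyst-controlled stereochemistry.

Key step: step 7

**Conventions, assumptions and remarks**

- TBS is tert-butyldimethylsilyl, TBSO is tert-butyldimethylsilyloxy and Ipc is isopinocampheyl. (−)-Ipc2BOMe is the borinate made from (+)-α-pinene and (+)-Ipc2BOMe is its enantiomer.
- Assumption: the allylborane from (−)-Ipc2BOMe transfers allyl to the Si face of an aldehyde RCHO and its enantiomer to the Re face, the accepted sense for these reagents.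
- Assumption: the chromium catalyst built from (1R,2S)-1-amino-2-indanol delivers the diene to the Re face of an α-unbranched aldehyde, the sense accepted for this catalyst family. If it proved otherwise, the enantiomeric catalyst would be used with no other change.
- Remark: the descriptor of C6' alternates between S and R along the route only because the CIP ranking of its two methylene neighbours changes; its spatial arrangement is the same throughout.

## Route

**Step 1**
Reactants: 1 3-phenylpropanal
Product: 3 (R)-1-phenylhex-5-en-3-ol, via borinate ester 2 (not isolated)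
Conditions: (−)-Ipc2BOMe, CH2=CHCH2MgBr, Et2O, −78 °C → rt; then 1, −78 °C; then NaOH, H2O2, rt
Reagents that add atoms: CH2=CHCH2MgBr, C=CC[Mg]Br (source of the allyl group, passed on through the allylborane formed in the flask); (−)-Ipc2BOMe, COB([C@@H]1C[C@@H]2C[C@@H](C2(C)C)[C@H]1C)[C@@H]1C[C@@H]2C[C@@H](C2(C)C)[C@H]1C (its boron and Ipc groups remain in 2 only)
Why: Brown allylation through a closed six-membered chair transition state; the pinene-derived ligands direct allyl to the Si face of the unbranched aldehyde, which sets C8' as R, and oxidative work-up cleaves the B–O bond of 2.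

**Step 2**
Reactants: 3 (R)-1-phenylhex-5-en-3-ol
Product: 4 (R)-3-(TBSO)-1-phenylhex-5-ene
Conditions: TBSCl, imidazole, DMF, rt
Reagents that add atoms: tert-butyldimethylsilyl chloride, CC(C)(C)[Si](C)(C)Cl
Why: Standard silylation of an unhindered secondary alcohol through the N-silylimidazolium species; the stereocentre is not touched.

**Step 3**
Reactants: 4 (R)-3-(TBSO)-1-phenylhex-5-ene
Product: 6 (R)-3-(TBSO)-5-phenylpentanal, via ozonide 5 (not isolated)
Conditions: O3, CH2Cl2, −78 °C (stopped at first excess); then PPh3, −78 °C → rt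
Reagents that add atoms: ozone, [O-][O+]=O
Why: Ozonolysis of the terminal alkene (cycloaddition, cycloreversion and recombination to the 1,2,4-trioxolane 5) followed by neutral phosphine reduction. The isolated monoalkylbenzene ring reacts with ozone far more slowly than the alkene at −78 °C, and the absence of base spares the β-silyloxy aldehyde from elimination.

**Step 4**
Reactants: 6 (R)-3-(TBSO)-5-phenylpentanal
Product: 8 (4R,6R)-6-(TBSO)-8-phenyloct-1-en-4-ol, via borinate ester 7 (not isolated)
Conditions: (+)-Ipc2BOMe, CH2=CHCH2MgBr, Et2O, −78 °C → rt; then 6, −78 °C; then NaOH, H2O2, rt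
Reagents that add atoms: CH2=CHCH2MgBr, C=CC[Mg]Br (allyl group); (+)-Ipc2BOMe, COB([C@H]1C[C@H]2C[C@H](C2(C)C)[C@@H]1C)[C@H]1C[C@H]2C[C@H](C2(C)C)[C@@H]1C (retained in 7 only)
Why: Brown allylation with the enantiomeric reagent, which attacks the Re face and sets C6' 1,3-anti to C8'. Reagent control should dominate because a β-silyloxy group exerts only a weak 1,3-bias in closed allylboration transition states.

**Step 5**
Reactants: 8 (4R,6R)-6-(TBSO)-8-phenyloct-1-en-4-ol
Product: 9 (4R,6R)-4,6-bis(TBSO)-8-phenyloct-1-ene
Conditions: TBSCl, imidazole, DMF, rt → 40 °C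
Reagents that add atoms: tert-butyldimethylsilyl chloride, CC(C)(C)[Si](C)(C)Cl
Why: Silylation of the second secondary alcohol; the two bulky, non-chelating silyl ethers are the form the key step needs.

**Step 6**
Reactants: 9 (4R,6R)-4,6-bis(TBSO)-8-phenyloct-1-ene
Product: 11 (3S,5R)-3,5-bis(TBSO)-7-phenylheptanal, via ozonide 10 (not isolated)
Conditions: O3, CH2Cl2, −78 °C; then PPh3, −78 °C → rt
Reagents that add atoms: ozone, [O-][O+]=O
Why: Ozonolysis with reductive work-up as in step 3; the aldehyde should be used promptly, since β-silyloxy aldehydes eliminate on prolonged contact with silica or base.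

**Step 7**
Reactants: 11 (3S,5R)-3,5-bis(TBSO)-7-phenylheptanal; 12 (E)-1-methoxybuta-1,3-diene
Product: 13 (2S,6R)-6-[(2R,4R)-2,4-bis(TBSO)-6-phenylhexyl]-2-methoxy-5,6-dihydro-2H-pyran
Conditions: [Cr(L)Cl] (5 mol %; trivalent chromium; L = dianion of the Schiff base from (1R,2S)-1-amino-2-indanol and 3-(1-adamantyl)-2-hydroxy-5-methylbenzaldehyde), 4 Å molecular sieves, minimum t-BuOMe, rt
Reagents that add atoms: none
Why: The Lewis-acidic chromium centre binds the aldehyde oxygen of 11 and the electron-rich diene adds in a concerted, asynchronous [4+2] cycloaddition, its unsubstituted CH2 terminus bonding to the carbonyl carbon (C3'–C4') slightly ahead of bonding of the carbonyl oxygen to the methoxy-bearing carbon (O–C6). The closest known reaction type is the chromium Schiff-base catalysed hetero-Diels–Alder reaction of 1-alkoxybutadienes with unbranched aliphatic aldehydes, silyloxy-substituted ones included. The one new ring, the 5,6-dihydro-2H-pyran, is closed by intermolecular cycloaddition, both ring bonds forming in the same event, and its alkene (C1'=C2') is cis because it is endocyclic. C4' is set by the catalyst, which is taken to expose the Re face of the bound aldehyde and so gives 4'R, syn to the C6' silyloxy group. The acetal carbon is set cis to the C4' substituent by the endo transition state, but this centre is removed in step 8 and need not be controlled. The step needs catalyst control over the resident C6' centre, reaction at C=O only, and the regiochemistry fixed by the polarised diene. The substrate supports this because it is unbranched at the α-carbon, its silyl ethers cannot chelate chromium, and the β-stereocentre has only a weak intrinsic bias. The sieves keep the catalyst dry, and the volatile diene is easily separated from the non-volatile cycloadduct.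

**Step 8**
Reactants: 13 (2S,6R)-6-[(2R,4R)-2,4-bis(TBSO)-6-phenylhexyl]-2-methoxy-5,6-dihydro-2H-pyran
Product: 15 (R)-6-[(2R,4R)-2,4-bis(TBSO)-6-phenylhexyl]-5,6-dihydro-2H-pyran-2-one, via lactol 14 (not isolated)
Conditions: PPTS, acetone/H2O, rt; then MnO2, CH2Cl2, rt
Reagents that add atoms: water, O
Why: Mild acid-catalysed acetal hydrolysis through the allylic oxocarbenium ion gives lactol 14, whose allylic hemiacetal C–H is oxidised by activated MnO2 to the conjugated lactone. Secondary TBS ethers tolerate PPTS, and the acetal stereocentre disappears.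

**Step 9**
Reactants: 15 (R)-6-[(2R,4R)-2,4-bis(TBSO)-6-phenylhexyl]-5,6-dihydro-2H-pyran-2-one
Product: 16 (2Z,5R,7R,9R)-7,9-bis(TBSO)-5-hydroxy-N-methoxy-N-methyl-11-phenylundec-2-enamide
Conditions: MeNH(OMe)·HCl, AlMe3, CH2Cl2, 0 °C; aq. KNaC4H4O6 work-up
Reagents that add atoms: N,O-dimethylhydroxylamine hydrochloride, CNOC.Cl
Why: Weinreb aminolysis of a lactone: the oxophilic aluminium amide activates and attacks the carbonyl carbon (1,2-addition) and the ring opens to the aluminium alkoxide. The Z geometry is inherited from the ring and no bond to a stereocentre is broken.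

**Step 10**
Reactants: 16 (2Z,5R,7R,9R)-7,9-bis(TBSO)-5-hydroxy-N-methoxy-N-methyl-11-phenylundec-2-enamide
Product: 17 (2Z,5R,7S,9R)-5,7,9-tris(TBSO)-N-methoxy-N-methyl-11-phenylundec-2-enamide
Conditions: TBSOTf, 2,6-lutidine, CH2Cl2, −78 → 0 °C (crude 16 used at once)
Reagents that add atoms: tert-butyldimethylsilyl triflate, CC(C)(C)[Si](C)(C)OS(=O)(=O)C(F)(F)F
Why: Fast low-temperature silylation with a silyl triflate and a hindered base caps O4' before the hydroxy amide can re-close to the lactone; the amide is inert to these conditions.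

**Step 11**
Reactants: 17 (2Z,5R,7S,9R)-5,7,9-tris(TBSO)-N-methoxy-N-methyl-11-phenylundec-2-enamide
Product: 18 (2Z,5R,7S,9R)-5,7,9-tris(TBSO)-11-phenylundec-2-enal
Conditions: i-Bu2AlH, THF, −78 °C; aq. KNaC4H4O6, 0 °C
Reagents that add atoms: none
Why: Reduction of a Weinreb amide stops at the aldehyde level because the five-membered aluminium chelate of the tetrahedral adduct collapses only on work-up. The cold, near-neutral tartrate work-up and direct use of the crude enal are meant to preserve the Z geometry.

**Step 12**
Reactants: 18 (2Z,5R,7S,9R)-5,7,9-tris(TBSO)-11-phenylundec-2-enal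
Product: 20 (4S,5Z,8R,10S,12R)-8,10,12-tris(TBSO)-14-phenyltetradeca-1,5-dien-4-ol, via borinate ester 19 (not isolated)
Conditions: (−)-Ipc2BOMe, CH2=CHCH2MgBr, Et2O, −78 °C → rt; then 18, −78 °C; then NaOH, H2O2, 0 °C → rt
Reagents that add atoms: CH2=CHCH2MgBr, C=CC[Mg]Br (allyl group); (−)-Ipc2BOMe, COB([C@@H]1C[C@@H]2C[C@@H](C2(C)C)[C@H]1C)[C@@H]1C[C@@H]2C[C@@H](C2(C)C)[C@H]1C (retained in 19 only)
Why: Brown allylation of an enal is a pure 1,2-addition at −78 °C through the closed chair transition state. Si-face delivery sets C6 (C4 of 20) as S under reagent control, and the neutral, cold conditions give the Z-enal no opportunity to isomerise.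

**Step 13**
Reactants: 20 (4S,5Z,8R,10S,12R)-8,10,12-tris(TBSO)-14-phenyltetradeca-1,5-dien-4-ol
Product: 21 (4S,5Z,8R,10S,12R)-8,10,12-tris(TBSO)-14-phenyltetradeca-1,5-dien-4-yl prop-2-enoate
Conditions: CH2=CHCOCl, i-Pr2NEt, DMAP (cat.), CH2Cl2, −20 → 0 °C
Reagents that add atoms: acryloyl chloride, C=CC(=O)Cl
Why: O-acylation of the secondary allylic alcohol with an acid chloride and amine base; the C–O bond at C6 is not broken, so the configuration is retained.

**Step 14**
Reactants: 21 (4S,5Z,8R,10S,12R)-8,10,12-tris(TBSO)-14-phenyltetradeca-1,5-dien-4-yl prop-2-enoate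
Product: 22 (S)-6-[(1Z,4R,6S,8R)-4,6,8-tris(TBSO)-10-phenyldec-1-en-1-yl]-5,6-dihydro-2H-pyran-2-one
Conditions: RuCl2(PCy3)2(=CHPh) (first-generation Grubbs catalyst, 10 mol %), Ti(OiPr)4 (0.3 equiv), CH2Cl2 (2 mM), 40 °C
Reagents that add atoms: none
Why: Ring-closing metathesis: the ruthenium alkylidene loads on the unhindered terminal alkene, closes the six-membered ring onto the acrylate and releases ethylene. The internal, allylically branched C1'=C2' alkene is a much poorer substrate for this less active catalyst, and Ti(OiPr)4 breaks up the unproductive carbonyl chelate.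

**Step 15**
Reactants: 22 (S)-6-[(1Z,4R,6S,8R)-4,6,8-tris(TBSO)-10-phenyldec-1-en-1-yl]-5,6-dihydro-2H-pyran-2-one
Product: 23 (S)-6-[(1Z,4R,6S,8R)-4,6,8-trihydroxy-10-phenyldec-1-en-1-yl]-5,6-dihydro-2H-pyran-2-one (CNP0206968.1)
Conditions: HF (48 % aq.), MeCN, 0 °C → rt
Reagents that add atoms: none
Why: Fluoride-driven cleavage of three secondary silyl ethers under mildly acidic, non-basic conditions, which avoids Michael addition, lactone opening and alkene isomerisation; no stereocentre is involved.

## Compound list

1 | 3-phenylpropanal | O=CCCc1ccccc1 | starting material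
2 | (R)-1-phenylhex-5-en-3-yl bis[(1R,2S,3R,5R)-isopinocampheyl]borinate | C=CC[C@H](OB([C@@H]1C[C@@H]2C[C@@H](C2(C)C)[C@H]1C)[C@@H]1C[C@@H]2C[C@@H](C2(C)C)[C@H]1C)CCc1ccccc1 | intermediate
3 | (R)-1-phenylhex-5-en-3-ol | C=CC[C@H](O)CCc1ccccc1 | intermediate
4 | (R)-3-(TBSO)-1-phenylhex-5-ene | C=CC[C@H](O[Si](C)(C)C(C)(C)C)CCc1ccccc1 | intermediate
5 | 3-[(2R)-2-(TBSO)-4-phenylbutyl]-1,2,4-trioxolane (both epimers at the ring carbon) | C1OC(C[C@H](O[Si](C)(C)C(C)(C)C)CCc2ccccc2)OO1 | intermediate
6 | (R)-3-(TBSO)-5-phenylpentanal | O=CC[C@H](O[Si](C)(C)C(C)(C)C)CCc1ccccc1 | intermediate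
7 | (4R,6R)-6-(TBSO)-8-phenyloct-1-en-4-yl bis[(1S,2R,3S,5S)-isopinocampheyl]borinate | C=CC[C@@H](OB([C@H]1C[C@H]2C[C@H](C2(C)C)[C@@H]1C)[C@H]1C[C@H]2C[C@H](C2(C)C)[C@@H]1C)C[C@H](O[Si](C)(C)C(C)(C)C)CCc1ccccc1 | intermediate
8 | (4R,6R)-6-(TBSO)-8-phenyloct-1-en-4-ol | C=CC[C@@H](O)C[C@H](O[Si](C)(C)C(C)(C)C)CCc1ccccc1 | intermediate
9 | (4R,6R)-4,6-bis(TBSO)-8-phenyloct-1-ene | C=CC[C@@H](O[Si](C)(C)C(C)(C)C)C[C@H](O[Si](C)(C)C(C)(C)C)CCc1ccccc1 | intermediate
10 | 3-[(2S,4R)-2,4-bis(TBSO)-6-phenylhexyl]-1,2,4-trioxolane (both epimers at the ring carbon) | C1OC(C[C@@H](O[Si](C)(C)C(C)(C)C)C[C@H](O[Si](C)(C)C(C)(C)C)CCc2ccccc2)OO1 | intermediate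
11 | (3S,5R)-3,5-bis(TBSO)-7-phenylheptanal | O=CC[C@@H](O[Si](C)(C)C(C)(C)C)C[C@H](O[Si](C)(C)C(C)(C)C)CCc1ccccc1 | intermediate
12 | (E)-1-methoxybuta-1,3-diene | CO/C=C/C=C | starting material
13 | (2S,6R)-6-[(2R,4R)-2,4-bis(TBSO)-6-phenylhexyl]-2-methoxy-5,6-dihydro-2H-pyran (cis) | CO[C@@H]1C=CC[C@H](C[C@@H](O[Si](C)(C)C(C)(C)C)C[C@H](O[Si](C)(C)C(C)(C)C)CCc2ccccc2)O1 | intermediate
14 | (6R)-6-[(2R,4R)-2,4-bis(TBSO)-6-phenylhexyl]-5,6-dihydro-2H-pyran-2-ol (both anomers) | OC1C=CC[C@H](C[C@@H](O[Si](C)(C)C(C)(C)C)C[C@H](O[Si](C)(C)C(C)(C)C)CCc2ccccc2)O1 | intermediate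
15 | (R)-6-[(2R,4R)-2,4-bis(TBSO)-6-phenylhexyl]-5,6-dihydro-2H-pyran-2-one | O=C1C=CC[C@H](C[C@@H](O[Si](C)(C)C(C)(C)C)C[C@H](O[Si](C)(C)C(C)(C)C)CCc2ccccc2)O1 | intermediate
16 | (2Z,5R,7R,9R)-7,9-bis(TBSO)-5-hydroxy-N-methoxy-N-methyl-11-phenylundec-2-enamide | CON(C)C(=O)/C=C\C[C@@H](O)C[C@@H](O[Si](C)(C)C(C)(C)C)C[C@H](O[Si](C)(C)C(C)(C)C)CCc1ccccc1 | intermediate
17 | (2Z,5R,7S,9R)-5,7,9-tris(TBSO)-N-methoxy-N-methyl-11-phenylundec-2-enamide | CON(C)C(=O)/C=C\C[C@@H](O[Si](C)(C)C(C)(C)C)C[C@@H](O[Si](C)(C)C(C)(C)C)C[C@H](O[Si](C)(C)C(C)(C)C)CCc1ccccc1 | intermediate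
18 | (2Z,5R,7S,9R)-5,7,9-tris(TBSO)-11-phenylundec-2-enal | O=C/C=C\C[C@@H](O[Si](C)(C)C(C)(C)C)C[C@@H](O[Si](C)(C)C(C)(C)C)C[C@H](O[Si](C)(C)C(C)(C)C)CCc1ccccc1 | intermediate
19 | (4S,5Z,8R,10S,12R)-8,10,12-tris(TBSO)-14-phenyltetradeca-1,5-dien-4-yl bis[(1R,2S,3R,5R)-isopinocampheyl]borinate | C=CC[C@H](OB([C@@H]1C[C@@H]2C[C@@H](C2(C)C)[C@H]1C)[C@@H]1C[C@@H]2C[C@@H](C2(C)C)[C@H]1C)/C=C\C[C@@H](O[Si](C)(C)C(C)(C)C)C[C@@H](O[Si](C)(C)C(C)(C)C)C[C@H](O[Si](C)(C)C(C)(C)C)CCc1ccccc1 | intermediate
20 | (4S,5Z,8R,10S,12R)-8,10,12-tris(TBSO)-14-phenyltetradeca-1,5-dien-4-ol | C=CC[C@H](O)/C=C\C[C@@H](O[Si](C)(C)C(C)(C)C)C[C@@H](O[Si](C)(C)C(C)(C)C)C[C@H](O[Si](C)(C)C(C)(C)C)CCc1ccccc1 | intermediate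
21 | (4S,5Z,8R,10S,12R)-8,10,12-tris(TBSO)-14-phenyltetradeca-1,5-dien-4-yl prop-2-enoate | C=CC[C@H](OC(=O)C=C)/C=C\C[C@@H](O[Si](C)(C)C(C)(C)C)C[C@@H](O[Si](C)(C)C(C)(C)C)C[C@H](O[Si](C)(C)C(C)(C)C)CCc1ccccc1 | intermediate
22 | (S)-6-[(1Z,4R,6S,8R)-4,6,8-tris(TBSO)-10-phenyldec-1-en-1-yl]-5,6-dihydro-2H-pyran-2-one | O=C1C=CC[C@@H](/C=C\C[C@@H](O[Si](C)(C)C(C)(C)C)C[C@@H](O[Si](C)(C)C(C)(C)C)C[C@H](O[Si](C)(C)C(C)(C)C)CCc2ccccc2)O1 | intermediate
23 | (S)-6-[(1Z,4R,6S,8R)-4,6,8-trihydroxy-10-phenyldec-1-en-1-yl]-5,6-dihydro-2H-pyran-2-one | O=C1C=CC[C@@H](/C=C\C[C@@H](O)C[C@@H](O)C[C@H](O)CCc2ccccc2)O1 | target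

## Step count and least certain steps

Total: 15 steps. Longest linear sequence: 15 steps, from 1 to 23; 12 enters at step 7.

**Step 7 (key step).** Facial selectivity may be eroded if the pairing of catalyst and the C6' centre is mismatched. The cycloaddition may also be slow for a bulky, non-volatile aldehyde under nearly solvent-free conditions, and the Lewis acid could trigger β-elimination of the C6' silyloxy group.
Fallback, from 11 to 15: 11 would be allylated with the borane from (+)-Ipc2BOMe and CH2=CHCH2MgBr (Re-face delivery, as in step 4) to give the borinate (4R,6R,8R)-6,8-bis(TBSO)-10-phenyldec-1-en-4-yl bis[(1S,2R,3S,5S)-isopinocampheyl]borinate F1. Oxidative work-up would give the homoallylic alcohol (4R,6R,8R)-6,8-bis(TBSO)-10-phenyldec-1-en-4-ol F2. Acylation with acryloyl chloride would give the acrylate (4R,6R,8R)-6,8-bis(TBSO)-10-phenyldec-1-en-4-yl prop-2-enoate F3. Ring-closing metathesis of F3 with RuCl2(H2IMes)(PCy3)(=CHPh) (second-generation Grubbs catalyst) would close the same unsaturated lactone and rejoin the route at 15. This costs one more step and a further stoichiometric borane.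

**Step 9.** The aluminium amide may add in conjugate fashion to C2' (which would also scramble the alkene geometry by addition and elimination), and the hydroxy amide may re-close to the lactone during isolation.
Fallback, from 15 to 18: 15 would be reduced with i-Bu2AlH (2.5 equiv, CH2Cl2, −78 → 0 °C) to the diol (2Z,5R,7R,9R)-7,9-bis(TBSO)-11-phenylundec-2-ene-1,5-diol F4. Silylation of both hydroxyls (TBSOTf, 2,6-lutidine) would give (2Z,5R,7S,9R)-1,5,7,9-tetrakis(TBSO)-11-phenylundec-2-ene F5. Selective removal of the primary allylic silyl ether (HF·pyridine buffered with pyridine, THF, 0 °C) would give the allylic alcohol (2Z,5R,7S,9R)-5,7,9-tris(TBSO)-11-phenylundec-2-en-1-ol F6. Buffered Dess–Martin oxidation of F6 would rejoin the route at 18. This replaces three steps by four and uses no nitrogen nucleophile.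

**Step 11.** The Z-enal may isomerise to the E-enal during work-up or on silica, and over-reduction to the allylic alcohol is possible.
Fallback, from 17 to 20: 17 would be treated with CH2=CHCH2MgBr (THF, −78 °C), the chelated adduct releasing the allyl ketone (5Z,8R,10S,12R)-8,10,12-tris(TBSO)-14-phenyltetradeca-1,5-dien-4-one F7 on cold, buffered work-up. Corey–Bakshi–Shibata reduction of F7 with the (R)-2-methyl oxazaborolidine and catecholborane (toluene, −78 °C; alkenyl as the large group) would give the 4S alcohol and rejoin the route at 20. No free Z-enal is handled, at the price of a ketone whose allylic methylene must be kept away from acid and base.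

**Step 14.** The internal Z-alkene may be engaged, with loss of the side chain through butenolide formation or Z/E scrambling by secondary metathesis, and the electron-poor acrylate may turn over slowly.
Fallback, from 18 to 23: an auxiliary-controlled acetate aldol of 18 with the titanium enolate of (R)-3-acetyl-4-benzylthiazolidine-2-thione (TiCl4, i-Pr2NEt, CH2Cl2, −78 °C) would give (3S,4Z,7R,9S,11R)-1-[(4R)-4-benzyl-2-thioxothiazolidin-3-yl]-3-hydroxy-7,9,11-tris(TBSO)-13-phenyltridec-4-en-1-one F8. The auxiliary enantiomer is chosen on the chelated chair model and would be exchanged if the sense proved reversed. Silylation (TBSOTf, 2,6-lutidine) would give the tetrakis-silyl ether F9. Reduction with i-Bu2AlH would release the auxiliary and give the aldehyde (3S,4Z,7R,9S,11R)-3,7,9,11-tetrakis(TBSO)-13-phenyltridec-4-enal F10. Still–Gennari olefination ((CF3CH2O)2P(O)CH2CO2Me, KN(SiMe3)2, 18-crown-6, THF, −78 °C) would give methyl (2Z,5S,6Z,9R,11S,13R)-5,9,11,13-tetrakis(TBSO)-15-phenylpentadeca-2,6-dienoate F11. HF in MeCN would then remove all silyl groups and close the lactone, arriving at 23. This takes five steps in place of four and uses no metathesis.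

## Further compounds

F1 | step 7 | (4R,6R,8R)-6,8-bis(TBSO)-10-phenyldec-1-en-4-yl bis[(1S,2R,3S,5S)-isopinocampheyl]borinate | C=CC[C@@H](OB([C@H]1C[C@H]2C[C@H](C2(C)C)[C@@H]1C)[C@H]1C[C@H]2C[C@H](C2(C)C)[C@@H]1C)C[C@@H](O[Si](C)(C)C(C)(C)C)C[C@H](O[Si](C)(C)C(C)(C)C)CCc1ccccc1
F2 | step 7 | (4R,6R,8R)-6,8-bis(TBSO)-10-phenyldec-1-en-4-ol | C=CC[C@@H](O)C[C@@H](O[Si](C)(C)C(C)(C)C)C[C@H](O[Si](C)(C)C(C)(C)C)CCc1ccccc1
F3 | step 7 | (4R,6R,8R)-6,8-bis(TBSO)-10-phenyldec-1-en-4-yl prop-2-enoate | C=CC[C@@H](OC(=O)C=C)C[C@@H](O[Si](C)(C)C(C)(C)C)C[C@H](O[Si](C)(C)C(C)(C)C)CCc1ccccc1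
F4 | step 9 | (2Z,5R,7R,9R)-7,9-bis(TBSO)-11-phenylundec-2-ene-1,5-diol | OC/C=C\C[C@@H](O)C[C@@H](O[Si](C)(C)C(C)(C)C)C[C@H](O[Si](C)(C)C(C)(C)C)CCc1ccccc1
F5 | step 9 | (2Z,5R,7S,9R)-1,5,7,9-tetrakis(TBSO)-11-phenylundec-2-ene | CC(C)(C)[Si](C)(C)OC/C=C\C[C@@H](O[Si](C)(C)C(C)(C)C)C[C@@H](O[Si](C)(C)C(C)(C)C)C[C@H](O[Si](C)(C)C(C)(C)C)CCc1ccccc1
F6 | step 9 | (2Z,5R,7S,9R)-5,7,9-tris(TBSO)-11-phenylundec-2-en-1-ol | OC/C=C\C[C@@H](O[Si](C)(C)C(C)(C)C)C[C@@H](O[Si](C)(C)C(C)(C)C)C[C@H](O[Si](C)(C)C(C)(C)C)CCc1ccccc1
F7 | step 11 | (5Z,8R,10S,12R)-8,10,12-tris(TBSO)-14-phenyltetradeca-1,5-dien-4-one | C=CCC(=O)/C=C\C[C@@H](O[Si](C)(C)C(C)(C)C)C[C@@H](O[Si](C)(C)C(C)(C)C)C[C@H](O[Si](C)(C)C(C)(C)C)CCc1ccccc1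
F8 | step 14 | (3S,4Z,7R,9S,11R)-1-[(4R)-4-benzyl-2-thioxothiazolidin-3-yl]-3-hydroxy-7,9,11-tris(TBSO)-13-phenyltridec-4-en-1-one | S=C1SC[C@@H](Cc2ccccc2)N1C(=O)C[C@H](O)/C=C\C[C@@H](O[Si](C)(C)C(C)(C)C)C[C@@H](O[Si](C)(C)C(C)(C)C)C[C@H](O[Si](C)(C)C(C)(C)C)CCc1ccccc1
F9 | step 14 | (3S,4Z,7R,9S,11R)-1-[(4R)-4-benzyl-2-thioxothiazolidin-3-yl]-3,7,9,11-tetrakis(TBSO)-13-phenyltridec-4-en-1-one | S=C1SC[C@@H](Cc2ccccc2)N1C(=O)C[C@H](O[Si](C)(C)C(C)(C)C)/C=C\C[C@@H](O[Si](C)(C)C(C)(C)C)C[C@@H](O[Si](C)(C)C(C)(C)C)C[C@H](O[Si](C)(C)C(C)(C)C)CCc1ccccc1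
F10 | step 14 | (3S,4Z,7R,9S,11R)-3,7,9,11-tetrakis(TBSO)-13-phenyltridec-4-enal | O=CC[C@H](O[Si](C)(C)C(C)(C)C)/C=C\C[C@@H](O[Si](C)(C)C(C)(C)C)C[C@@H](O[Si](C)(C)C(C)(C)C)C[C@H](O[Si](C)(C)C(C)(C)C)CCc1ccccc1
F11 | step 14 | methyl (2Z,5S,6Z,9R,11S,13R)-5,9,11,13-tetrakis(TBSO)-15-phenylpentadeca-2,6-dienoate | COC(=O)/C=C\C[C@H](O[Si](C)(C)C(C)(C)C)/C=C\C[C@@H](O[Si](C)(C)C(C)(C)C)C[C@@H](O[Si](C)(C)C(C)(C)C)C[C@H](O[Si](C)(C)C(C)(C)C)CCc1ccccc1
A1 | alternative 1 | cis-3,5-bis(TBSO)cyclohexanone (meso, 3R,5S) | O=C1C[C@@H](O[Si](C)(C)C(C)(C)C)C[C@@H](O[Si](C)(C)C(C)(C)C)C1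
A2 | alternative 1 | (4S,6R)-4,6-bis(TBSO)oxepan-2-one | O=C1C[C@@H](O[Si](C)(C)C(C)(C)C)C[C@@H](O[Si](C)(C)C(C)(C)C)CO1
A3 | alternative 2 | diisopropyl{[(3S)-5-(4-methoxybenzyloxy)pent-1-en-3-yl]oxy}{[(4R,6S,8R)-6,8-bis(TBSO)-10-phenyldec-1-en-4-yl]oxy}silane | C=C[C@H](CCOCc1ccc(OC)cc1)O[Si](C(C)C)(C(C)C)O[C@H](CC=C)C[C@@H](O[Si](C)(C)C(C)(C)C)C[C@H](O[Si](C)(C)C(C)(C)C)CCc1ccccc1
A4 | alternative 2 | (Z)-2,2-diisopropyl-1,3-dioxa-2-silacyclooct-5-ene with the 2-(4-methoxybenzyloxy)ethyl group at C4 (S) and the (2S,4R)-2,4-bis(TBSO)-6-phenylhexyl group at C8 (R) | COc1ccc(COCC[C@H]2/C=C\C[C@H](C[C@@H](O[Si](C)(C)C(C)(C)C)C[C@H](O[Si](C)(C)C(C)(C)C)CCc3ccccc3)O[Si](C(C)C)(C(C)C)O2)cc1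
A5 | alternative 3 | methyl (5S,9R,11S,13R)-5-hydroxy-9,11,13-tris(TBSO)-15-phenylpentadeca-2,6-diynoate | COC(=O)C#CC[C@H](O)C#CC[C@@H](O[Si](C)(C)C(C)(C)C)C[C@@H](O[Si](C)(C)C(C)(C)C)C[C@H](O[Si](C)(C)C(C)(C)C)CCc1ccccc1
A6 | alternative 3 | (S)-6-[(1Z,4R,6S,8R)-4,6,8-tris(TBSO)-10-phenyldec-1-en-1-yl]-5,6-dihydro-2H-pyran-2-one (identical with 22) | O=C1C=CC[C@@H](/C=C\C[C@@H](O[Si](C)(C)C(C)(C)C)C[C@@H](O[Si](C)(C)C(C)(C)C)C[C@H](O[Si](C)(C)C(C)(C)C)CCc2ccccc2)O1
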